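In a one-step world, with free monomer held at its charge, a living end would add units at a steady pace; each flask here has three steps.

    free monomer + initiator → living end + monomer in chains (k1 = 1.09 M⁻¹ h⁻¹)
    free monomer + living end → monomer in chains + living end, rate k2*[living end]*[free monomer] (k2 = 6.93 M⁻¹ h⁻¹)
    protic impurity + free monomer → quenched substrate (k3 = 0.147 M⁻¹ h⁻¹)

| setting | teal | violet |
|---|---|---|
| free monomer | 3.0 M | 0.80 M |
| protic impurity | 0.600 M | 0.600 M |
| initiator | 19 mM | 19 mM |
| time | 8.0 h | 8.0 h |

- the average divides the monomer in chains by the number of chains begun, living and dead together
- run time (teal): 8.0 h

* which of the two ends with the longer chains by the average number of monomer units in a chain (chains begun, living or dead) ("neither" if they lie within 10%) (teal / violet / neither)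
* average number of monomer units in a chain (chains begun, living or dead) at the end, teal
* average number of monomer units in a chain (chains begun, living or dead) at the end, violet

For you at the bench, by my own reckoning:

1. In teal, the initiator's half-life at charge is 0.212 h, shorter than the run, so expect living ends early, close to the 19 mM charged.

2. In teal, protic impurity has a half-life of 1.6 h by its step with free monomer, the other concentrations as charged. That step uses up free monomer too, but no step of the scheme removes a living end.

3. Keep one number, the pace: the units one living end adds per hour with free monomer at its charge, which is the growth constant times that charge. It is 20.8 h⁻¹ in teal and 5.54 h⁻¹ in violet, so at the charge a living end grows faster in teal than in violet.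

4. Pace times run time gives 166 units in teal and 44.4 in violet. The fraction of free monomer left falls as you wait, so I guess a mean fraction of 0.5, which gives 83.0 and 22.2.

5. Leave the free monomer of both flasks as charged, since the pace is proportional to it.

The forecast says teal, with 86.5 and 19.6, noting that “the impurity step consumes monomer but doesn't kill chains”. Its figures differ from my rougher ones.

The flasks give teal: 86.6 in teal and 19.6 in violet.

The difference in free monomer is the main reason: violet, given teal's free monomer, reaches 86.6 instead of 19.6, a factor of 4.43. The ratio of the paces is 3.75. Measured against pace times time, teal's chains reach a fraction 0.522 and violet's 0.441.

The rate constants are assumed; the rest is arithmetic.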